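**Plan** (locants: C1 = methyl-bearing ring-fusion carbon; C2, C3 = CH2 of the five-membered ring; C4 = C(OH)(i-Pr); C5 = ring-fusion CH; C6 = CH–O-aroyl; C7 = C=O; C8 = C(OH)Me; C9 = CHOH; C10 = CH2)
1. Late cuts: the phenol benzyl ether, the cis-8,9-diol (back to a C7-keto C8=C9 enone), the C6 aroyl ester, then C8=C9 (ring-closing metathesis, seven-membered ring) and the C4–isopropyl bond (back to a C4 ketone).
2. Key cut, C1–C5: the remaining cyclopentanone holds a β-hydroxy ketone O=C4–C5H–C6H(OH) whose α-carbon C5 is bonded to the quaternary C1. This is the retron of an epoxy alcohol semipinacol shift, so ring C1–C2–C3–C4–C5 is traced to a cyclobutanol C1–C2–C3–C4 carrying a C5–C6 oxirane on C4.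
3. Forward: four-membered ring first (asymmetric allylation gives cyclobutanone 7), union with enynol 12 at C4, trans-reduction, epoxidation, 4→5 ring expansion, isopropyl addition, metathesis to the seven-membered ring, oxidation, acylation, dihydroxylation, debenzylation.
4. Stereochemistry: C1 from the chiral palladium catalyst; a temporary C7 centre (lipase resolution) makes the Sharpless epoxidation matched and arm-selective; C5 (inversion) and C6 (retention) come from the oxirane; C4 by addition anti to the C5 side chain; C8 and C9 by osmylation anti to the angular methyl.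

Key step: step 10

Remark: the sense of induction in step 4 is assumed to parallel the six-membered-ring series (the (S)-PHOX ligand giving the (S)-2-allyl-2-methyl ketone), so the (R)-ligand is specified; the lipase in step 6 is assumed to treat ethynyl as the smaller substituent.

Step 1
Reactants: 1 cyclopentane-1,3-dione
Product: 2 2-diazocyclopentane-1,3-dione
Conditions: p-ABSA, Et3N, MeCN, 0 °C → rt
Reagents that add atoms: 4-acetamidobenzenesulfonyl azide CC(=O)Nc1ccc(cc1)S(=O)(=O)N=[N+]=[N-]
Why: Regitz diazo transfer to the doubly activated methylene of a cyclic 1,3-diketone is routine.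

Step 2
Reactants: 2 2-diazocyclopentane-1,3-dione; 3 prop-2-en-1-ol (allyl alcohol)
Product: 5 prop-2-en-1-yl 2-oxocyclobutane-1-carboxylate (racemic), via acylketene 4 (not isolated)
Conditions: hν (300 nm), 3 (5 equiv), CH2Cl2, rt
Reagents that add atoms: none
Why: Photochemical Wolff rearrangement of the 2-diazo-1,3-diketone contracts the ring to an acylketene that the alcohol traps, a standard entry to 2-oxocyclobutanecarboxylates (room temperature avoids thermal rearrangement of the allyl β-keto ester).

Step 3
Reactants: 5 prop-2-en-1-yl 2-oxocyclobutane-1-carboxylate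
Product: 6 prop-2-en-1-yl 1-methyl-2-oxocyclobutane-1-carboxylate (racemic)
Conditions: MeI, K2CO3, acetone, 50 °C
Reagents that add atoms: iodomethane CI
Why: C-alkylation of the β-keto ester under mild carbonate conditions installs the future C1 methyl without opening the strained ring.

Step 4
Reactants: 6 prop-2-en-1-yl 1-methyl-2-oxocyclobutane-1-carboxylate
Product: 7 (2R)-2-methyl-2-(prop-2-en-1-yl)cyclobutan-1-one
Conditions: Pd2(dba)3 (2.5 mol%), (R)-(CF3)3-t-BuPHOX [(R)-2-{2-[bis(4-(trifluoromethyl)phenyl)phosphanyl]-5-(trifluoromethyl)phenyl}-4-tert-butyl-4,5-dihydrooxazole] (6 mol%), PhMe, 20 °C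
Reagents that add atoms: none
Why: Decarboxylative asymmetric allylic alkylation (Tsuji allylation; oxidative addition of zerovalent palladium, loss of CO2, C-allylation inside the chiral coordination sphere) is precedented for α-quaternary cyclobutanones, and the ligand sets the quaternary centre C1 as (R).

Step 5
Reactants: 8 2-methylprop-2-enal (methacrolein); 9 ethynylmagnesium bromide
Product: 11 2-methylpent-1-en-4-yn-3-yl acetate (racemic), via magnesium alkoxide 10 (not isolated)
Conditions: THF, −78 → 0 °C; then Ac2O, 0 °C → rt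
Reagents that add atoms: acetic anhydride CC(=O)OC(C)=O
Why: 1,2-Addition of the alkynyl Grignard reagent to the enal followed by acetylation of the magnesium alkoxide in the same flask.

Step 6
Reactants: 11 2-methylpent-1-en-4-yn-3-yl acetate (racemic)
Product: 12 (3S)-2-methylpent-1-en-4-yn-3-ol
Conditions: immobilized Candida antarctica lipase B, phosphate buffer pH 7/MTBE, 30 °C, stopped below half conversion
Reagents that add atoms: none
Why: Lipase kinetic resolution by enantioselective ester hydrolysis; by the empirical size rule for secondary alcohols (slim ethynyl as the medium group, branched isopropenyl as the large group) the (S)-acetate should be cleaved, leaving the (R)-acetate behind.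

Step 7
Reactants: 12 (3S)-2-methylpent-1-en-4-yn-3-ol; 7 (2R)-2-methyl-2-(prop-2-en-1-yl)cyclobutan-1-one
Product: 14 (2R)-1-[(3S)-3-hydroxy-4-methylpent-4-en-1-yn-1-yl]-2-methyl-2-(prop-2-en-1-yl)cyclobutan-1-ol (both epimers at the ring carbinol carbon C4), via dilithio alkynolate 13 (not isolated)
Conditions: 12, n-BuLi (2.1 equiv), THF, −78 °C; then 7, −78 → −20 °C; aq NH4Cl
Reagents that add atoms: none
Why: Acetylide addition to the strained, electrophilic cyclobutanone joins the two fragments at C4; the new carbinol centre is formed without control, which is harmless because C4 becomes the ketone carbon in step 10.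

Step 8
Reactants: 14 alkynyl cyclobutanol
Product: 15 (2R)-1-[(1E,3R)-3-hydroxy-4-methylpenta-1,4-dien-1-yl]-2-methyl-2-(prop-2-en-1-yl)cyclobutan-1-ol (both C4 epimers; the C7 descriptor changes by priority only)
Conditions: Red-Al [NaAlH2(OCH2CH2OMe)2], THF, 0 °C → rt; aq Rochelle salt
Reagents that add atoms: none
Why: Hydroxyl-directed trans-hydroalumination of the but-2-yne-1,4-diol unit gives the E-alkene needed for a trans-oxirane, and the isolated alkenes are inert.

Step 9
Reactants: 15 (E)-ene-diol
Product: 16 (2R)-1-{(2R,3S)-3-[(1S)-1-hydroxy-2-methylprop-2-en-1-yl]oxiran-2-yl}-2-methyl-2-(prop-2-en-1-yl)cyclobutan-1-ol (both C4 epimers; oxirane C5 R, C6 S)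
Conditions: Ti(OiPr)4 (0.2 equiv), L-(+)-DIPT (0.24 equiv), t-BuOOH (2 equiv), 4 Å MS, CH2Cl2, −20 °C
Reagents that add atoms: tert-butyl hydroperoxide CC(C)(C)OO
Why: Sharpless asymmetric epoxidation in its matched mode: with L-(+)-tartrate the (7R) secondary allylic alcohol is the fast-reacting configuration for the E-disubstituted C5=C6 arm and the slow one for the isopropenyl arm, so only C5=C6 should be epoxidized, erythro to the C7 hydroxyl and independent of the C4 configuration (tertiary allylic alcohols are poor substrates for the titanium tartrate).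

Step 10
Reactants: 16 epoxy cyclobutanol (both C4 epimers)
Product: 17 (2S,3R)-2-[(1R,2S)-1,2-dihydroxy-3-methylbut-3-en-1-yl]-3-methyl-3-(prop-2-en-1-yl)cyclopentan-1-one
Conditions: ZnBr2 (0.3 equiv), CH2Cl2, 0 °C; aq NaHCO3
Reagents that add atoms: none
Why: The Lewis acid, held between the C7 hydroxyl and the oxirane oxygen, polarizes the distal C5–O bond (as in C3-selective openings of 2,3-epoxy alcohols), and as this bond breaks the antiperiplanar C4–C1 σ-bond of the cyclobutanol shifts from C4 to C5 while the carbinol oxygen becomes the C4 ketone; this is the semipinacol rearrangement of a 2,3-epoxy alcohol, a known reaction class that includes cyclobutanol-to-cyclopentanone expansions. No ring is closed by cyclization: the five-membered ring arises by a 1,2-alkyl shift that inserts C5 between C4 and C1 of the four-membered ring, driven by about 20 kcal/mol of strain release and by carbonyl formation, and it forges the hindered bond between C5 and the quaternary C1. C5 is formed with inversion at the migration terminus and C6 keeps its epoxide configuration, so the Sharpless oxirane alone fixes H5 trans to the C1 methyl and syn to O6; C1 migrates with retention and the C4 centre is erased, so both epimers of 16 should converge on 17. The step needs migration of the quaternary C1 and not the C3 methylene: the more substituted, more electron-rich ring carbon is the better migrating group, and either C4 epimer can place the C4–C1 bond anti to the breaking C–O bond by rotation about C4–C5. A competing hydride or alkenyl shift from C7 would need cleavage of the proximal C6–O bond and has no strain release behind it.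

Step 11
Reactants: 17 cyclopentanone diol
Product: 18 (1R,2S,3R)-2-[(1R,2S)-1,2-dihydroxy-3-methylbut-3-en-1-yl]-3-methyl-1-(propan-2-yl)-3-(prop-2-en-1-yl)cyclopentan-1-ol
Conditions: i-PrMgCl (5 equiv), CeCl3 (5 equiv), THF, −78 → −40 °C; aq NH4Cl
Reagents that add atoms: isopropylmagnesium chloride CC(C)[Mg]Cl
Why: Organocerium addition (low basicity suppresses enolization, retro-aldol cleavage and β-hydride reduction) should enter the cyclopentanone anti to the adjacent C5 side chain, placing the new hydroxyl cis to that chain and setting C4 as (R).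

Step 12
Reactants: 18 diene triol
Product: 19 (3R,3aS,4R,5S,8aR)-6,8a-dimethyl-3-(propan-2-yl)-1,2,3,3a,4,5,8,8a-octahydroazulene-3,4,5-triol
Conditions: second-generation Hoveyda–Grubbs catalyst (5 mol%), CH2Cl2 (0.005 M), 40 °C
Reagents that add atoms: none
Why: Ring-closing metathesis between the allyl group on C1 and the 1,1-disubstituted alkene on C7 closes the seven-membered ring as the trisubstituted C8=C9 alkene; the trans-disposed arms on C1 and C5 give the trans-fused hydroazulene and free hydroxyls are tolerated.

Step 13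
Reactants: 19 bicyclic triol
Product: 20 (3R,3aS,4R,8aR)-3,4-dihydroxy-6,8a-dimethyl-3-(propan-2-yl)-2,3,3a,4,8,8a-hexahydroazulen-5(1H)-one
Conditions: MnO2 (activated, excess), CH2Cl2, rt
Reagents that add atoms: none
Why: MnO2 oxidizes only the allylic C7 alcohol, leaves the saturated secondary C6 and tertiary C4 hydroxyls, and erases the temporary C7 stereocentre.

Step 14
Reactants: 20 hydroxy enone; 21 4-(benzyloxy)benzoyl chloride
Product: 22 (3R,3aS,4R,8aR)-3-hydroxy-6,8a-dimethyl-5-oxo-3-(propan-2-yl)-1,2,3,3a,4,5,8,8a-octahydroazulen-4-yl 4-(benzyloxy)benzoate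
Conditions: Et3N, DMAP (cat.), CH2Cl2, 0 °C → rt
Reagents that add atoms: none
Why: DMAP-catalyzed acylation of the only secondary hydroxyl (C6); the tertiary C4 hydroxyl does not react and the mild amine base should not epimerize the α-ketol centre.

Step 15
Reactants: 22 enone ester
Product: 23 (3R,3aS,4R,6S,7S,8aR)-3,6,7-trihydroxy-6,8a-dimethyl-5-oxo-3-(propan-2-yl)decahydroazulen-4-yl 4-(benzyloxy)benzoate
Conditions: OsO4 (5 mol%), NMO, citric acid, t-BuOH/H2O 1:1, rt
Reagents that add atoms: osmium tetroxide O=[Os](=O)(=O)=O; N-methylmorpholine N-oxide C[N+]1([O-])CCOCC1; water O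
Why: Catalytic syn-dihydroxylation (Upjohn conditions, citric acid for an electron-poor alkene) should deliver both hydroxyls to the α face, anti to the angular C1 methyl that shields the β face of C8=C9 in the trans-fused hydroazulene, setting C8 (S) and C9 (S).

Step 16
Reactants: 23 benzyl-protected diol ester
Product: 24 (3R,3aS,4R,6S,7S,8aR)-3,6,7-trihydroxy-6,8a-dimethyl-5-oxo-3-(propan-2-yl)decahydroazulen-4-yl 4-hydroxybenzoate (target)
Conditions: H2 (1 atm), 10% Pd/C, EtOAc, rt
Reagents that add atoms: none
Why: Hydrogenolysis of the benzyl aryl ether under neutral conditions frees the phenol without touching the ester, ketone or alcohols, and no alkene remains at this stage.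

**Compound list**
1 | cyclopentane-1,3-dione | O=C1CCC(=O)C1 | starting material
2 | 2-diazocyclopentane-1,3-dione | O=C1CCC(=O)C1=[N+]=[N-] | intermediate
3 | prop-2-en-1-ol (allyl alcohol) | C=CCO | starting material
4 | 2-(oxomethylidene)cyclobutan-1-one (acylketene) | O=C=C1CCC1=O | intermediate
5 | prop-2-en-1-yl 2-oxocyclobutane-1-carboxylate (racemic) | C=CCOC(=O)C1CCC1=O | intermediate
6 | prop-2-en-1-yl 1-methyl-2-oxocyclobutane-1-carboxylate (racemic) | C=CCOC(=O)C1(C)CCC1=O | intermediate
7 | (2R)-2-methyl-2-(prop-2-en-1-yl)cyclobutan-1-one | O=C1CC[C@]1(C)CC=C | intermediate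
8 | 2-methylprop-2-enal (methacrolein) | CC(=C)C=O | starting material
9 | ethynylmagnesium bromide | C#C[Mg]Br | starting material
10 | bromomagnesium 2-methylpent-1-en-4-yn-3-olate (racemic) | C#CC(O[Mg]Br)C(C)=C | intermediate
11 | 2-methylpent-1-en-4-yn-3-yl acetate (racemic) | C#CC(OC(C)=O)C(C)=C | intermediate
12 | (3S)-2-methylpent-1-en-4-yn-3-ol | C#C[C@@H](O)C(C)=C | intermediate
13 | C,O-dilithio derivative of 12 | [Li]C#C[C@@H](O[Li])C(C)=C | intermediate
14 | (2R)-1-[(3S)-3-hydroxy-4-methylpent-4-en-1-yn-1-yl]-2-methyl-2-(prop-2-en-1-yl)cyclobutan-1-ol, both epimers at the ring carbinol carbon | OC1(C#C[C@@H](O)C(C)=C)CC[C@]1(C)CC=C | intermediate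
15 | (2R)-1-[(1E,3R)-3-hydroxy-4-methylpenta-1,4-dien-1-yl]-2-methyl-2-(prop-2-en-1-yl)cyclobutan-1-ol, both epimers at the ring carbinol carbon | OC1(/C=C/[C@@H](O)C(C)=C)CC[C@]1(C)CC=C | intermediate
16 | (2R)-1-{(2R,3S)-3-[(1S)-1-hydroxy-2-methylprop-2-en-1-yl]oxiran-2-yl}-2-methyl-2-(prop-2-en-1-yl)cyclobutan-1-ol, both epimers at the ring carbinol carbon | OC1([C@@H]2O[C@H]2[C@@H](O)C(C)=C)CC[C@]1(C)CC=C | intermediate
17 | (2S,3R)-2-[(1R,2S)-1,2-dihydroxy-3-methylbut-3-en-1-yl]-3-methyl-3-(prop-2-en-1-yl)cyclopentan-1-one | O=C1CC[C@](C)(CC=C)[C@H]1[C@@H](O)[C@@H](O)C(C)=C | intermediate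
18 | (1R,2S,3R)-2-[(1R,2S)-1,2-dihydroxy-3-methylbut-3-en-1-yl]-3-methyl-1-(propan-2-yl)-3-(prop-2-en-1-yl)cyclopentan-1-ol | CC(C)[C@]1(O)CC[C@](C)(CC=C)[C@H]1[C@@H](O)[C@@H](O)C(C)=C | intermediate
19 | (3R,3aS,4R,5S,8aR)-6,8a-dimethyl-3-(propan-2-yl)-1,2,3,3a,4,5,8,8a-octahydroazulene-3,4,5-triol | CC(C)[C@]1(O)CC[C@]2(C)CC=C(C)[C@H](O)[C@H](O)[C@H]21 | intermediate
20 | (3R,3aS,4R,8aR)-3,4-dihydroxy-6,8a-dimethyl-3-(propan-2-yl)-2,3,3a,4,8,8a-hexahydroazulen-5(1H)-one | CC(C)[C@]1(O)CC[C@]2(C)CC=C(C)C(=O)[C@H](O)[C@H]21 | intermediate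
21 | 4-(benzyloxy)benzoyl chloride | O=C(Cl)c1ccc(OCc2ccccc2)cc1 | starting material
22 | (3R,3aS,4R,8aR)-3-hydroxy-6,8a-dimethyl-5-oxo-3-(propan-2-yl)-1,2,3,3a,4,5,8,8a-octahydroazulen-4-yl 4-(benzyloxy)benzoate | CC(C)[C@]1(O)CC[C@]2(C)CC=C(C)C(=O)[C@H](OC(=O)c3ccc(OCc4ccccc4)cc3)[C@H]21 | intermediate
23 | (3R,3aS,4R,6S,7S,8aR)-3,6,7-trihydroxy-6,8a-dimethyl-5-oxo-3-(propan-2-yl)decahydroazulen-4-yl 4-(benzyloxy)benzoate | CC(C)[C@]1(O)CC[C@]2(C)C[C@H](O)[C@](C)(O)C(=O)[C@H](OC(=O)c3ccc(OCc4ccccc4)cc3)[C@H]21 | intermediate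
24 | (3R,3aS,4R,6S,7S,8aR)-3,6,7-trihydroxy-6,8a-dimethyl-5-oxo-3-(propan-2-yl)decahydroazulen-4-yl 4-hydroxybenzoate | CC(C)[C@]1(O)CC[C@]2(C)C[C@H](O)[C@](C)(O)C(=O)[C@H](OC(=O)c3ccc(O)cc3)[C@H]21 | target

**Step count and risks**
Total steps: 16. Longest linear sequence: 14 (steps 1–4 and 7–16); steps 5–6 form the side branch.

Steps most likely to fail:

Step 10. The rearrangement may be diverted by a hydride or alkenyl shift from the free C7 carbinol after cleavage of the C6–O bond, by bromide opening of the oxirane, or by migration of the C3 methylene in place of the quaternary C1. The fallback sets out from 16 and comes back at 17. It removes the free C7 donor from the substrate: the secondary C7 hydroxyl is capped selectively (TBSCl, imidazole, DMF; the tertiary cyclobutanol stays free) to give the C7 tert-butyldimethylsilyl ether of 16 F1. F1 is rearranged with BF3·OEt2 in CH2Cl2 at −78 °C, where only the free cyclobutanol can drive a shift and the bulky silyloxy group shields C6, giving the C7 tert-butyldimethylsilyl ether of 17 F2. HF·pyridine in THF at 0 °C then returns 17.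

Step 11. The β-alkoxide formed from the free aldol hydroxyl may trigger retro-aldol cleavage or enolization (loss of the C5 configuration), the hindered ketone may be reduced by β-hydride transfer, or facial selectivity may be poor. The fallback sets out from 17 and comes back at 18. The aldol diol is tied up first (2,2-dimethoxypropane, PPTS, CH2Cl2) as the 6,7-O-isopropylidene acetal of 17 F3, so that no β-alkoxide can form. Addition of i-PrLi/CeCl3 in THF at −78 °C, again anti to the now rigid dioxolane on C5, gives the 6,7-O-isopropylidene acetal of 18 F4. Aqueous AcOH/THF then releases 18.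

Step 15. Osmylation of the hindered, electron-poor enone may be slow, or may occur from the β face because the α-oriented C6 aroyloxy group crowds the α face. The fallback sets out from 20 and comes back at 23. Dihydroxylation is moved ahead of the acylation so that the free α-oriented C6 hydroxyl can direct the reagent by hydrogen bonding: stoichiometric OsO4·TMEDA in CH2Cl2 at −78 °C, then aq NaHSO3, gives (3R,3aS,4R,6S,7S,8aR)-3,4,6,7-tetrahydroxy-6,8a-dimethyl-3-(propan-2-yl)octahydroazulen-5(1H)-one F5. The cis-8,9-diol is masked (2-methoxypropene, PPTS) as the 8,9-O-isopropylidene acetal of F5 F6. The remaining secondary C6 hydroxyl is acylated with 21 (Et3N, DMAP) to give the 6-O-[4-(benzyloxy)benzoyl] derivative of F6 F7, and aq TFA/THF at 0 °C removes the acetal to give 23.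

Further compounds
F1 | step 10 | C7 tert-butyldimethylsilyl ether of 16 (configuration as in 16, both ring-carbinol epimers) | OC1([C@@H]2O[C@H]2[C@@H](O[Si](C)(C)C(C)(C)C)C(C)=C)CC[C@]1(C)CC=C
F2 | step 10 | C7 tert-butyldimethylsilyl ether of 17 | O=C1CC[C@](C)(CC=C)[C@H]1[C@@H](O)[C@@H](O[Si](C)(C)C(C)(C)C)C(C)=C
F3 | step 11 | 6,7-O-isopropylidene acetal of 17 | O=C1CC[C@](C)(CC=C)[C@H]1[C@H]2OC(C)(C)O[C@H]2C(C)=C
F4 | step 11 | 6,7-O-isopropylidene acetal of 18 | CC(C)[C@]1(O)CC[C@](C)(CC=C)[C@H]1[C@H]2OC(C)(C)O[C@H]2C(C)=C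
F5 | step 15 | (3R,3aS,4R,6S,7S,8aR)-3,4,6,7-tetrahydroxy-6,8a-dimethyl-3-(propan-2-yl)octahydroazulen-5(1H)-one | CC(C)[C@]1(O)CC[C@]2(C)C[C@H](O)[C@](C)(O)C(=O)[C@H](O)[C@H]21
F6 | step 15 | 8,9-O-isopropylidene acetal of F5 | CC(C)[C@]1(O)CC[C@]2(C)C[C@@H]3OC(C)(C)O[C@]3(C)C(=O)[C@H](O)[C@H]21
F7 | step 15 | 6-O-[4-(benzyloxy)benzoyl] derivative of F6 | CC(C)[C@]1(O)CC[C@]2(C)C[C@@H]3OC(C)(C)O[C@]3(C)C(=O)[C@H](OC(=O)c4ccc(OCc5ccccc5)cc4)[C@H]21
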